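The easy step is the lead at 15 d: both earlier runs end with more isomer of the product A than target.

| flask | solid substrate | remark | time |
|---|---|---|---|
| epsilon | 0.50 M | run made earlier |  |
| theta | 2 M | run made earlier |  |
| flask | 1.0 M |  | 15 d |

| run | time / d | target / % | isomer of the product A / % |
|---|---|---|---|
| epsilon | 2.00 | 10.0 | 8.8 |
| epsilon | 4.00 | 6.6 | 12.6 |
| epsilon | 6.00 | 4.5 | 12.7 |
| epsilon | 8.00 | 4.7 | 12.8 |
| epsilon | 10.0 | 3.4 | 13.8 |
| epsilon | 12.0 | 3.6 | 13.8 |
| epsilon | 15.0 | 1.8 | 11.9 |
| theta | 2.00 | 8.1 | 7.0 |
| theta | 4.00 | 6.7 | 11.7 |
| theta | 6.00 | 5.4 | 13.2 |
| theta | 8.00 | 4.7 | 14.0 |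
| theta | 10.0 | 3.0 | 13.5 |
| theta | 12.0 | 1.7 | 12.6 |
| theta | 15.0 | 0.8 | 12.7 |

(standard deviation of a reading: 1 percentage point)

- as a solid, counted per litre of solution: solid substrate
- what may be going on: target <-> isomer of the product B; starting material -> intermediate; intermediate <-> isomer of the product A; intermediate <-> target; intermediate -> side product; solid substrate <-> starting material
- at the start none of the solid substrate is in solution

* ratio of target to isomer of the product A at 12 h
* ratio of target to isomer of the product A at 15 d
* which of target and isomer of the product A there is more of at 15 d

But the ratio is harder: [target] is the smaller term. The last readings give 0.151 in the epsilon run and 0.0630 in the theta run. Pooled, they give 0.106, with mean [isomer of the product A] of 12.3 %.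

The scatter of a pair of target readings, divided by that mean, is the standard error of the pooled ratio, 0.0575. The scatter of isomer of the product A adds a correction of 0.00609, less than that error. The two runs differ by 0.0883, less than the 0.115 expected for their difference. So pooling is allowed, and my reckoning for the 1.0 M flask is 0.106 give or take 0.0575, which keeps isomer of the product A ahead. The time 12 h lies before the first reading, so that ratio is an extrapolation.

The forecast says 3, 0.11 and isomer of the product A, holding that “the solid loading hardly matters”.

The 1.0 M flask gives 2.27 at 12 h and 0.140 at 15 d, and isomer of the product A leads.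

    target ⇌ isomer of the product B (K = 2.30, k = 0.240 /h)
    starting material → intermediate (k = 0.0890 /h)
    intermediate ⇌ isomer of the product A (K = 3.00, k = 0.00760 /h)
    intermediate ⇌ target (K = 0.620, k = 0.0350 /h)
    intermediate → side product (k = 0.0280 /h)
    solid substrate ⇌ starting material, rate k6*(cs6 - [starting material]) while solid is left; crystals form when [starting material] > cs6 (solubility = 0.410 M, k = 0.780 /h)

That late ratio stands 0.0340 above 0.106, within 0.0575. The neighbouring flask, with 0.25 M of solid substrate, holds 11.4 % of isomer of the product A at 15 d, so a pair of readings there would carry a standard error of 0.0618. Its ratio is 0.137, which stands 0.0310 above 0.106, within that error.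

The data come from a simulation with made-up constants; noise was put on by code.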